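The route rests on disconnecting the O1–C2 bond of the dihydropyran ring. C2 is a tertiary ether carbon. With a temporary C3=C4 double bond it becomes allylic and, through C4a and C8a, conjugated with the phenol oxygen O1. A C2 carbinol therefore ionises easily to a planar cation (a vinyl o-quinone methide after proton loss). The precursor is an open-chain, racemic (E)-styryl tertiary alcohol that already carries the full side chain and comes from one Heck coupling with racemic (E,E)-geranyllinalool. A chiral Brønsted acid erases its stereocentre, closes the ring and writes C2 in one enantioconvergent operation. Sodium in ethanol then saturates C3=C4 and frees the 6-hydroxyl.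

Key step: step 5

Numbering: chroman numbering (O1, C2, C3, C4, C4a, C5–C8, C8a; side chain C1'–C13') is used for all compounds, also for the open-chain ones.
The sense of induction in step 5 is not assigned in advance. It is to be checked on the first run, and both enantiomers of the acid are equally available.

Step 1
Reactants: 1 2,3,5-trimethylhydroquinone
Product: 2 2,3,5-trimethyl-1,4-phenylene diacetate
Conditions: Ac2O, pyridine, DMAP (cat.), CH2Cl2, 0 °C to rt
Reagents that add atoms: acetic anhydride CC(=O)OC(C)=O
Why: DMAP-catalysed O-acylation of both phenols masks the oxidation-prone hydroquinone, and no stereocentre is formed.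

Step 2
Reactants: 2 2,3,5-trimethyl-1,4-phenylene diacetate
Product: 3 4-hydroxy-2,3,6-trimethylphenyl acetate
Conditions: n-BuNH2 (1.05 equiv), THF, 0 °C to rt
Reagents that add atoms: none
Why: In this chemoselective aminolysis of an aryl ester, the acetate next to the ring C–H is far more accessible than the one flanked by two ortho-methyl groups, so one equivalent of amine should free only the phenol that becomes O1.

Step 3
Reactants: 3 4-hydroxy-2,3,6-trimethylphenyl acetate
Product: 4 4-hydroxy-3-iodo-2,5,6-trimethylphenyl acetate
Conditions: NIS, TsOH·H2O (cat.), MeCN, 0 °C, dark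
Reagents that add atoms: N-iodosuccinimide O=C1CCC(=O)N1I
Why: In this electrophilic aromatic iodination the free phenol activates the only unsubstituted ring carbon (ortho to OH, the future C4a), and the para-acetoxy group blocks oxidation to the quinone.

Step 4
Reactants: 4 4-hydroxy-3-iodo-2,5,6-trimethylphenyl acetate; 5 (±)-(6E,10E)-geranyllinalool
Product: 6 (±)-4-hydroxy-3-[(1E,6E,10E)-3-hydroxy-3,7,11,15-tetramethylhexadeca-1,6,10,14-tetraen-1-yl]-2,5,6-trimethylphenyl acetate
Conditions: Pd(OAc)2 (cat.), n-Bu4NCl, NaHCO3, DMF, 50 °C, Ar, dark; chromatography on Et3N-deactivated silica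
Reagents that add atoms: none
Why: In this ligand-free Heck reaction the aryl-Pd species adds only to the monosubstituted vinyl group of 5, the hydrogen-free carbinol carbon leaves β-hydride elimination to the (E)-styryl alcohol as the only exit, the trisubstituted chain alkenes are inert, and the carbinol centre stays racemic, which is of no consequence.

Step 5
Reactants: 6 (±)-(E)-styryl tertiary alcohol
Product: 8 (2R)-3,4-didehydro-α-tocotrienyl acetate, via acid-bound vinyl o-quinone methide 7 (not isolated)
Conditions: 3,3'-bis(2,4,6-triisopropylphenyl)-BINOL N-triflylphosphoramide (10 mol %, the enantiomer that delivers the (2R)-chromene), 4 Å MS, toluene, −78 to −40 °C, dark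
Reagents that add atoms: none
Why: The strong chiral acid protonates the tertiary allylic hydroxyl of either enantiomer of 6, water leaves, and the planar aryl-conjugated allyl cation stays paired with the phosphoramide anion; proton transfer from the ortho-hydroxyl makes it the acid-bound vinyl o-quinone methide 7, in which O1 bonds to C2. The closest known reaction type is the N-triflylphosphoramide-catalysed intramolecular asymmetric allylic substitution of 2-(3-hydroxyalk-1-enyl)phenols to 2,2-disubstituted 2H-chromenes (contact-ion-pair catalysis). The pyran ring closes 6-endo-trig at the cation terminus C2, which is the same event as a disrotatory oxa-6π electrocyclisation of 7. C2 is the only new stereocentre and is set by the catalyst alone: the anion remains hydrogen-bonded to O1–H next to C2, its 3,3'-aryl groups tell the methyl group from the long chain, and since the old centre is destroyed both enantiomers of 6 should converge on (2R)-8. The step needs chemoselectivity over the three chain alkenes, over proton loss to a triene and over attack of C3'=C4' on C4; only the C2 carbinol is tertiary, allylic and phenol-conjugated at once and so ionises at a temperature at which isolated alkenes are not protonated. The C5 methyl group forces the allyl unit to the O1 side of the exocyclic C4a=C4 bond, so that intramolecular O-capture is the fastest exit.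

Step 6
Reactants: 8 (2R)-3,4-didehydro-α-tocotrienyl acetate
Product: 9 (2R,3'E,7'E)-α-tocotrienol
Conditions: Na (excess), abs. EtOH, reflux, Ar, dark; aq. NH4Cl
Reagents that add atoms: none
Why: In this dissolving-metal reduction only the arene-conjugated C3=C4 bond accepts electrons while the isolated trisubstituted alkenes do not, the ethoxide formed transesterifies the acetate, the resulting 6-phenoxide disfavours reductive cleavage of the allylic C2–O1 bond, and C2 is not touched.

Compound list
1 | 2,3,5-trimethylhydroquinone | Cc1cc(O)c(C)c(C)c1O | starting material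
2 | 2,3,5-trimethyl-1,4-phenylene diacetate | CC(=O)Oc1cc(C)c(OC(C)=O)c(C)c1C | intermediate
3 | 4-hydroxy-2,3,6-trimethylphenyl acetate | CC(=O)Oc1c(C)cc(O)c(C)c1C | intermediate
4 | 4-hydroxy-3-iodo-2,5,6-trimethylphenyl acetate | CC(=O)Oc1c(C)c(I)c(O)c(C)c1C | intermediate
5 | (±)-(6E,10E)-geranyllinalool, (6E,10E)-3,7,11,15-tetramethylhexadeca-1,6,10,14-tetraen-3-ol, racemic | CC(C)=CCC/C(C)=C/CC/C(C)=C/CCC(C)(O)C=C | starting material
6 | (±)-4-hydroxy-3-[(1E,6E,10E)-3-hydroxy-3,7,11,15-tetramethylhexadeca-1,6,10,14-tetraen-1-yl]-2,5,6-trimethylphenyl acetate, racemic at the carbinol | CC(C)=CCC/C(C)=C/CC/C(C)=C/CCC(C)(O)/C=C/c1c(C)c(OC(C)=O)c(C)c(C)c1O | intermediate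
7 | vinyl o-quinone methide, 4-acetoxy-2,3,5-trimethyl-6-[(6E,10E)-3,7,11,15-tetramethylhexadeca-2,6,10,14-tetraen-1-ylidene]cyclohexa-2,4-dien-1-one, exocyclic bond Z (allyl unit on the carbonyl side), C2=C3 geometry not fixed, hydrogen-bonded to the acid | CC(C)=CCC/C(C)=C/CC/C(C)=C/CCC(C)=C/C=C1\C(=O)C(C)=C(C)C(OC(C)=O)=C1C | intermediate
8 | (2R)-2,5,7,8-tetramethyl-2-[(3E,7E)-4,8,12-trimethyltrideca-3,7,11-trien-1-yl]-2H-chromen-6-yl acetate | CC(C)=CCC/C(C)=C/CC/C(C)=C/CC[C@]1(C)C=Cc2c(C)c(OC(C)=O)c(C)c(C)c2O1 | intermediate
9 | (2R,3'E,7'E)-α-tocotrienol | CC(C)=CCC/C(C)=C/CC/C(C)=C/CC[C@]1(C)CCc2c(C)c(O)c(C)c(C)c2O1 | target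

Total step count: 6. Longest linear sequence: 6 steps (1 → 2 → 3 → 4 → 6 → 8 → 9).

Steps most likely to fail

Step 5. The ion pair may not tell the methyl group from the chain well enough, which means poor facial selectivity at C2. The cation may also escape by proton loss or by capture by the nearest chain alkene. The fallback sets out from 3 and comes back at 9, and it sets the stereocentre before the ring is closed.
- Commercial (E,E,E)-geranylgeraniol and methyl chloroformate/pyridine give geranylgeranyl methyl carbonate F1.
- Phenol 3 is O-allylated with F1 at the more substituted allyl terminus to the (R)-tertiary aryl allyl ether F2. This is a Pd-catalysed asymmetric allylic alkylation of Tsuji–Trost type (Pd2(dba)3, chiral DACH-phenyl bis(diphenylphosphinobenzamide) ligand, CH2Cl2).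
- 9-BBN adds only to the vinyl group, and NaBO3 gives the primary alcohol F3.
- Tf2O/2,6-di-tert-butyl-4-methylpyridine at −78 °C forms the triflate. It alkylates the one free ortho carbon in a Friedel–Crafts closure of the C4–C4a bond to (R)-α-tocotrienyl acetate F4.
- K2CO3/MeOH then gives 9.

Step 4. Oxidative addition may be slow at the iodide flanked by OH and CH3. At the temperature then needed, the heat- and acid-sensitive carbinol may close or dehydrate prematurely, which would carry racemic material into step 5. The fallback sets out from 4 and comes back at 6, and it fixes the bond site and the alkene geometry in a preformed boron nucleophile.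
- Commercial (E,E)-farnesylacetone and ethynylmagnesium bromide give the racemic propargylic alcohol F5.
- Zr-catalysed hydroboration with pinacolborane (Cp2ZrHCl cat.), which touches only the terminal alkyne, gives the (E)-alkenylboronate F6.
- Suzuki–Miyaura coupling of F6 with 4 (Pd/SPhos, K3PO4, THF–H2O, rt) gives 6 at room temperature.

Step 6. The allylic C2–O1 bond may be cleaved reductively in the radical anion, and reduction may be incomplete or excessive. Configuration may also erode through thermal or light-induced ring opening of the chromene in boiling ethanol. The fallback sets out from 8 and comes back at 9.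
- K2CO3/MeOH at rt removes the acetate to give (R)-3,4-didehydro-α-tocotrienol F7.
- Homogeneous hydrogenation with RhCl(PPh3)3 (H2 1 atm, benzene–EtOH, rt) accepts the cis-disubstituted C3=C4 bond and leaves the trisubstituted chain alkenes, giving 9.

Further compounds
F1 | step 5 | (2E,6E,10E)-geranylgeranyl methyl carbonate | CC(C)=CCC/C(C)=C/CC/C(C)=C/CC/C(C)=C/COC(=O)OC
F2 | step 5 | 4-{[(3R,6E,10E)-3,7,11,15-tetramethylhexadeca-1,6,10,14-tetraen-3-yl]oxy}-2,3,6-trimethylphenyl acetate | CC(C)=CCC/C(C)=C/CC/C(C)=C/CC[C@](C)(C=C)Oc1cc(C)c(OC(C)=O)c(C)c1C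
F3 | step 5 | 4-{[(3R,6E,10E)-1-hydroxy-3,7,11,15-tetramethylhexadeca-6,10,14-trien-3-yl]oxy}-2,3,6-trimethylphenyl acetate | CC(C)=CCC/C(C)=C/CC/C(C)=C/CC[C@](C)(CCO)Oc1cc(C)c(OC(C)=O)c(C)c1C
F4 | step 5 | (2R,3'E,7'E)-α-tocotrienyl acetate | CC(C)=CCC/C(C)=C/CC/C(C)=C/CC[C@]1(C)CCc2c(C)c(OC(C)=O)c(C)c(C)c2O1
F5 | step 4 | (±)-(6E,10E)-3,7,11,15-tetramethylhexadeca-6,10,14-trien-1-yn-3-ol | CC(C)=CCC/C(C)=C/CC/C(C)=C/CCC(C)(O)C#C
F6 | step 4 | (±)-(1E,6E,10E)-3,7,11,15-tetramethyl-1-(4,4,5,5-tetramethyl-1,3,2-dioxaborolan-2-yl)hexadeca-1,6,10,14-tetraen-3-ol | CC(C)=CCC/C(C)=C/CC/C(C)=C/CCC(C)(O)/C=C/B1OC(C)(C)C(C)(C)O1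
F7 | step 6 | (2R,3'E,7'E)-3,4-didehydro-α-tocotrienol | CC(C)=CCC/C(C)=C/CC/C(C)=C/CC[C@]1(C)C=Cc2c(C)c(O)c(C)c(C)c2O1
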